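(The readings were generated by integration for substances that don't exist; scatter was added.)

Molar, not percent, is the unit to hold this bench in, because green and teal both stand at 70 °C with 0.205 M of second nucleophile, as the east run did.

| setting | west | east | north-east | green | teal |
|---|---|---|---|---|---|
| substrate | 0.41 M | 0.41 M | 0.42 M | 0.41 M | 0.80 M |
| first nucleophile | 0.51 M | 1.2 M | 0.389 M | 0.389 M | 0.800 M |
| second nucleophile | 0.205 M | 0.205 M | 0.205 M | 0.205 M | 0.205 M |
| protic impurity | 0.041 M | 0.041 M | 0.041 M | 0.0410 M | 0.0410 M |
| temperature | 55 °C | 70 °C | 55 °C | 70 °C | 70 °C |
| remark | run made earlier | run made earlier | run made earlier |  |  |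
| time |  |  |  | 15 d | 15 d |

| run | time / d | target / % |
|---|---|---|
| west | 1.25 | 17 |
| west | 2.50 | 30 |
| west | 6.00 | 46 |
| west | 15.0 | 58 |
| east | 2.08 | 75 |
| east | 4.00 | 81 |
| east | 6.00 | 81 |
| east | 8.00 | 79 |
| north-east | 1.25 | 13 |
| north-east | 2.50 | 26 |
| north-east | 6.00 | 40 |
| north-east | 15.0 | 52 |

(scatter of a reading: 1.5 percentage points)

1. the winner by amount of target, in percent of the substrate charged; "neither" if no more than 2 percentage points parts them (green / teal / neither)
2. how much target is there at the end, in percent of the substrate charged: green
3. how much target is there at the end, in percent of the substrate charged: teal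

- the analysis behind the earlier runs scatters by 1.5 percentage points, standard deviation
- steps thought possible: substrate -> intermediate; first nucleophile + intermediate -> target; second nucleophile + intermediate -> other capture product; intermediate -> solvolysis product; first nucleophile + protic impurity -> quenched reagent

To whoever takes over: leave both flasks their 15 d and don't add time. The east run stopped rising near 81% by 4.00 d, and 15 d is longer, so we expect the substrate to have reacted and the end to depend on how the intermediate was shared out. That plateau, with about 0.993 M of free first nucleophile on average, gives the reading K = 0.233 M. This is the half-share concentration, the free first nucleophile at which it takes as much intermediate as second nucleophile and solvolysis together; it works like a Michaelis constant.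

We take the protic impurity's 0.0410 M off the charge, which leaves 0.348 M free in green and 0.759 M in teal. The share at the start, 59.9% in green, brings green's mid-run level to 0.225 M, below K, so we reckon 49.2%. Teal starts at 76.5%, and we estimate its mid-run level at 0.453 M, above K, so we reckon 66.0%.

The forecast, a little above us, says 51% (47% to 57%) for green and 68% (63% to 75%) for teal: "Teal wins clearly".

The flasks give 51.4% for green and 68.2% for teal, with conversion 100% in green.

    substrate → intermediate (k = 0.0650 h⁻¹, Ea = 121 kJ mol⁻¹)
    first nucleophile + intermediate → target (k = 28.0 M⁻¹ h⁻¹, Ea = 79.0 kJ mol⁻¹)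
    second nucleophile + intermediate → other capture product (k = 23.0 M⁻¹ h⁻¹, Ea = 76.0 kJ mol⁻¹)
    intermediate → solvolysis product (k = 2.70 h⁻¹, Ea = 95.0 kJ mol⁻¹)
    first nucleophile + protic impurity → quenched reagent (k = 14.0 M⁻¹ h⁻¹, Ea = 75.0 kJ mol⁻¹)
    (constants at 70 °C)

Green ends with 0.137 M of first nucleophile, under K. Green with teal's first nucleophile starts at the same 76.5%, and its mid-run level of 0.602 M gives 72.1% by K; that flask holds 71.9% of target.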